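All runs were computed for substances that don't exist.

1. I started with an easy step. Equal portions at equal intervals make the charged c(coupling partner) climb in stairs, so I replaced the stairs by their mean, 19.0 mM in the flask. Over 15 min this gives an exposure of 285 mM·min, the time integral of charged c(coupling partner), consumption ignored.

2. The decision for the next run was whether half of winter's charge would do. Winter reached 285 mM·min at 10.0 min, the same exposure as the flask, so the flask trades partner for time.

| setting | spring | winter | flask |
|---|---|---|---|
| substrate | 19 mM | 19 mM | 19 mM |
| coupling partner | 14 mM (in portions, 3) | 57 mM (in portions, 3) | 28.5 mM (in portions, 3) |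
| free catalyst | 0.14 mM | 0.14 mM | 0.14 mM |
| remark | run made earlier; portions every 5.0 min | run made earlier; portions every 5.0 min | the portions of coupling partner follow each other after 5.0 min, the first at the start |
| time |  |  | 15 min |

| run | time / min | product / % | substrate / % |
|---|---|---|---|
| spring | 0.833 | 3 | 99 |
| spring | 2.50 | 0 | 101 |
| spring | 4.00 | 0 | 100 |
| spring | 6.00 | 5 | 95 |
| spring | 10.0 | 9 | 94 |
| winter | 2.00 | 4 | 96 |
| winter | 4.00 | 6 | 94 |
| winter | 5.00 | 9 | 91 |
| winter | 8.00 | 18 | 86 |
| winter | 10.0 | 18 | 80 |

(scatter of a reading: 1.5 percentage points)

- concentration of product at 15 min, in mM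
- concentration of substrate at 15 min, in mM

3. The mean has an error. Spring's reading at 10.0 min was 9 % product on 70.0 mM·min, twice winter's product per exposure, so in these scattered readings the yield of exposure fell as the level rose.

4. I therefore took two readings. Winter's reading at 10.0 min, at the same exposure, put c(product) in the flask at 3.42 mM. Winter's first interval, at the flask's mean level, gave a reading of 9 % by 5.00 min, and that pace carried to 15 min put c(product) in the flask at 5.13 mM.

5. I committed to the midpoint for the flask, 4.27 mM. Winter's readings at 10.0 min summed to 98.0 % of the substrate charged, so I took c(substrate) as the charge less that product, 14.7 mM. I kept the smaller charge.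

6. The forecast gave c(product) = 4.4 mM (3.3 mM to 5.6 mM) and c(substrate) = 14.6 mM (13.4 mM to 15.8 mM), a little above my product, reading spring as “roughly first order or steeper at low partner”.

7. The flask gave c(product) = 4.23 mM and c(substrate) = 14.7 mM, within the forecast's ranges.

    coupling partner + free catalyst ⇌ catalyst intermediate A (K = 26.0 M⁻¹, k = 690 M⁻¹ min⁻¹)
    substrate + catalyst intermediate A ⇌ catalyst intermediate B (K = 39.0 M⁻¹, k = 1200 M⁻¹ min⁻¹)
    catalyst intermediate B → by-product + catalyst intermediate C (k = 39.0 min⁻¹)
    catalyst intermediate C → catalyst intermediate D (k = 27.0 min⁻¹)
    catalyst intermediate D → free catalyst + product (k = 26.0 min⁻¹)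

In the flask, catalyst intermediate B had a half-life of 1.1 s by its own step alone, far shorter than the 33.0 min of the flask's slowest mode. At 15.0 min it was made 0.999 times as fast as it was used up, each step taken net, a steady state. Exposure 285 mM·min bought 22.3 % product in the flask. The neighbour with 110 mM of coupling partner had an exposure of 1100 mM·min, 3.86 times as much, for 1.73 times the product. That neighbour's c(product) was 7.31 mM, above the 5.6 mM at the high end of the forecast's range for the flask.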